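A small charge runs this flask, 7.5 mM of free catalyst under 0.050 M of starting material, and the oak readings are that same flask, followed so far.

- oak: starting material 0.050 M; free catalyst 7.5 mM; the very flask that is asked about, followed so far
- flask: starting material 0.050 M; free catalyst 7.5 mM; time 80 min

oak run (percent of the starting material charged)

| time / min | target / % | starting material / % |
|---|---|---|
| 1.33 | 21.8 | 48.7 |
| 3.00 | 31.5 | 30.7 |
| 8.00 | 30.7 | 21.3 |
| 15.0 | 25.8 | 16.3 |
| 40.0 | 13.3 | 8.1 |

(each reading ± 1 percentage point)

- when, up to 80 min, the flask holds most target
- the amount of target, in percent of the starting material charged, at that time



Two different species give you the slow decline in oak. From 15.0 min to 40.0 min target falls at 0.0265 min⁻¹ and starting material at 0.0280 min⁻¹, both read off scattered readings over that span. Run the target line back to zero time and it starts at 38.4%. Oak's target lies under that line by 15 percentage points at 1.33 min and by 4 points at 3.00 min, which gives a fast rate of 0.808 min⁻¹. Your reckoning takes both rates as constant up to the peak, which is an assumption.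

Call the fast rate over the slow one the rate ratio, 30.5, about 1.48 powers of ten. The peak comes at the natural log of this ratio over the difference of the rates, so your reckoning commits to 4.37 min and a height of 33.1%. The second gap stands on readings with a scatter of 1 point.

The forecast says 33.2% at 4.9 min, later than your time and close to your height: “It is flat, so the time is less certain than the height.”

The flask holds most target at 5.18 min, with 33.1%.

    starting material + free catalyst ⇌ isomer of the product A + free catalyst, rate k1*[starting material]*[free catalyst] forward; the back reaction follows from the equilibrium constant (K = 1.00, k = 0.810 M⁻¹ s⁻¹)
    starting material + free catalyst ⇌ target + free catalyst, rate k2*[starting material]*[free catalyst] forward; the back reaction follows from the equilibrium constant (K = 2.70, k = 0.650 M⁻¹ s⁻¹)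
    free catalyst + target → spent catalyst (k = 0.0210 M⁻¹ s⁻¹)
    target + free catalyst ⇌ isomer of the product B + free catalyst, rate k4*[free catalyst]*[target] forward; the back reaction follows from the equilibrium constant (K = 15.0, k = 0.220 M⁻¹ s⁻¹)

At 4.81 min target is still made 1.06 times as fast as it is used up, each step taken net. By 80.0 min that figure has fallen to 0.568. The rate ratio had put the crossing at 4.37 min, which is 0.810 min early. Carry it to the neighbour flask charged with 0.0019 M of free catalyst, a quarter of this charge: the steps making and using target each carry free catalyst as a factor, so your reckoning keeps the ratio at 30.5 and the height at 33.1%. That neighbour flask reaches 33.1%.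

(The runs stem from a simulated flask from invented constants; noise was put on by code.)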